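**Retrosynthetic overview**
1. Numbering (avarane type): ring A = C1–C4, C5, C10 (C4 bears =CH2). Ring B = C5–C10 (C8 is CHCH3; C9 is quaternary with CH2OH and CH2Ar). β is the face of the C5 methyl.
2. 27 ⇒ 18: the late steps only adjust oxidation level. Aryl C–H becomes CO2Me by ortho-lithiation, C9 CO2Et becomes CH2OH, and the C4 and C8 carbonyls become C=CH2, the C8 one then being hydrogenated to 8β-CH3.
3. 18 ⇒ enone ester 11 + benzyl bromide 16: one dissolving-metal reductive alkylation sets C10–H (trans fusion) and quaternary C9.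
4. 11 ⇒ hydrindenone 6 + ethyl diazoacetate 7: ring B is first made as the five-membered ring C5–C6–C7–C8–C10, then enlarged by inserting C9, with its carboxyl carbon, between C8 and C10. Enabling feature: C9 carries an oxidised one-carbon branch and lies between C8 (can be C=O) and ring-fusion C10 (can be vinylic), which is a 2-oxocycloalkanecarboxylate retron.
5. Ring order: ring A (from dione 1) → five-membered proto-ring B by desymmetrising benzoin closure (sets C5) → six-membered ring B by 1,2-vinyl shift. The arene is brought in intact.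

Key step: step 6

Assumption: the sense of induction of the aminoindanol-derived triazolium catalyst in step 2 is assigned by analogy. Both antipodes are available, and the one that makes C5 (S) is used.

**Step 1**
Reactants: 1 2-methylcyclohexane-1,3-dione; 2 acrolein
Product: 3 3-(1-methyl-2,6-dioxocyclohexyl)propanal
Conditions: H2O, rt
Reagents that add atoms: none
Why: Michael addition of the cyclic 1,3-dione through C5 to acrolein should give the prochiral keto aldehyde without forming a stereocentre.

**Step 2**
Reactants: 3 3-(1-methyl-2,6-dioxocyclohexyl)propanal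
Product: 4 (3aR,7aS)-3a-hydroxy-7a-methyloctahydroindene-3,7-dione (cis-fused ketol; C10-OH and C5-CH3 both β)
Conditions: aminoindanol-derived N-aryl triazolium salt (10 mol %), Et3N (10 mol %), THF, rt
Reagents that add atoms: none
Why: In this desymmetrising intramolecular crossed benzoin reaction the Breslow intermediate at the aldehyde carbon (C8) should add 5-exo-trig to one of the two enantiotopic ring ketones (C10), the chiral carbene choosing the ketone and thereby fixing C5 as S, while the short tether enforces the cis fusion.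

**Step 3**
Reactants: 4 (3aR,7aS)-3a-hydroxy-7a-methyloctahydroindene-3,7-dione
Product: 5 (7aS)-7a-methyl-2,5,6,7a-tetrahydro-1H-indene-3,7-dione (C10=C1 enone)
Conditions: SOCl2, pyridine, 0 °C
Reagents that add atoms: none
Why: Dehydration of the tertiary alcohol through its chlorosulfite (E2) can only run toward C1, because C5 is quaternary and C8 is a carbonyl, so a single conjugated enone should form and C5 stays untouched.

**Step 4**
Reactants: 5 (7aS)-7a-methyl-2,5,6,7a-tetrahydro-1H-indene-3,7-dione
Product: 6 (7aS)-7,7-ethylenedioxy-7a-methyl-1,2,5,6,7,7a-hexahydro-3H-inden-3-one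
Conditions: ethylene glycol, p-TsOH (cat.), 4 Å MS, rt
Reagents that add atoms: ethylene glycol OCCO
Why: Chemoselective ketalisation should take the saturated six-ring C4 ketone and leave the conjugated five-ring C8 carbonyl, as in the selective ketalisation of the Wieland–Miescher ketone.

**Step 5**
Reactants: 6 (7aS)-7,7-ethylenedioxy-7a-methyl-1,2,5,6,7,7a-hexahydro-3H-inden-3-one; 7 ethyl diazoacetate
Product: 9 ethyl 2-diazo-2-[(3S,7aS)-7,7-ethylenedioxy-3-hydroxy-7a-methyl-2,3,5,6,7,7a-hexahydro-1H-inden-3-yl]acetate, via ethyl lithiodiazoacetate 8 (not isolated)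
Conditions: LDA, THF, −78 °C; 6; AcOH, −78 °C
Reagents that add atoms: none
Why: Aldol-type 1,2-addition of lithiated diazoacetate to the enone carbonyl C8 should occur opposite the C5 methyl, and the C8 configuration does not matter because step 6 erases it.

**Step 6**
Reactants: 9 ethyl 2-diazo-2-[(3S,7aS)-7,7-ethylenedioxy-3-hydroxy-7a-methyl-2,3,5,6,7,7a-hexahydro-1H-inden-3-yl]acetate
Product: 11 ethyl (4aS)-5,5-ethylenedioxy-4a-methyl-2-oxo-2,3,4,4a,5,6,7,8-octahydronaphthalene-1-carboxylate, via deconjugated keto ester 10 (not isolated)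
Conditions: Rh2(OAc)4 (1 mol %), CH2Cl2, 0 °C → rt; then DBU (0.2 equiv), rt
Reagents that add atoms: none
Why: Rh2(OAc)4 expels N2 from 9 and leaves an electrophilic rhodium carbene at C9 next to the C8 carbinol; the C8–C10 bond then shifts to C9 while the hydroxyl oxygen closes to C8=O (semipinacol-type 1,2-shift), so the five-membered ring C5–C6–C7–C8–C10 becomes six-membered ring B with C9 and its ester carbon (the later CH2OH) inserted between C8 and C10. The closest known reaction type is the one-carbon homologation of cyclic ketones through their lithiodiazoacetate adducts with Rh(II), combined with the established preference for 1,2-vinyl over 1,2-alkyl migration in Rh carbenes from β-hydroxy-α-diazo esters. No ring is closed by cyclisation: an existing ring grows by a 1,2-shift, and ring A and the dioxolane are spectators. The selectivity needed is migration of C10 rather than C7; it is secured by the C10=C1 double bond, whose π electrons assist the shift (C7 is an unactivated CH2), whereas a Lewis-acid diazoacetate insertion on 6 would move C7. No lasting stereocentre is created: C8 becomes planar, C9–H of 10 is a β-dicarbonyl proton, catalytic DBU moves the C10=C1 bond into conjugation to give the tetrasubstituted C9=C10 enone ester 11, and quaternary C5 is untouched. The product holds, in ring B of final size, the C8 carbonyl, the C9 carboxyl and the electrophilic C10 that programme the setting of C8, C9 and C10 in steps 10–12.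

**Step 7**
Reactants: 12 2-methoxybenzene-1,3-diol
Product: 13 2-methoxy-1,3-bis(methoxymethoxy)benzene
Conditions: MOMCl, i-Pr2NEt, CH2Cl2, 0 °C → rt
Reagents that add atoms: chloromethyl methyl ether COCCl
Why: O-alkylation (MOM protection) masks both phenols as acetals that survive base, hydride and hydrogenation and later direct both ortho-lithiations.

**Step 8**
Reactants: 13 2-methoxy-1,3-bis(methoxymethoxy)benzene
Product: 15 [3-methoxy-2,4-bis(methoxymethoxy)phenyl]methanol, via aryllithium 14 (not isolated)
Conditions: n-BuLi, THF, 0 °C; (CH2O)n, 0 °C → rt; H2O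
Reagents that add atoms: formaldehyde (as paraformaldehyde) C=O
Why: Directed ortho-metalation next to an OMOM group (the two such positions are equivalent by symmetry), followed by hydroxymethylation, should give the benzylic alcohol in one operation.

**Step 9**
Reactants: 15 [3-methoxy-2,4-bis(methoxymethoxy)phenyl]methanol
Product: 16 1-(bromomethyl)-3-methoxy-2,4-bis(methoxymethoxy)benzene
Conditions: CBr4, PPh3, CH2Cl2, −20 → 0 °C, used at once
Reagents that add atoms: carbon tetrabromide BrC(Br)(Br)Br
Why: The Appel reaction converts the benzylic alcohol into the bromide under neutral conditions that spare the MOM acetals.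

**Step 10**
Reactants: 11 ethyl (4aS)-5,5-ethylenedioxy-4a-methyl-2-oxo-2,3,4,4a,5,6,7,8-octahydronaphthalene-1-carboxylate; 16 1-(bromomethyl)-3-methoxy-2,4-bis(methoxymethoxy)benzene
Product: 18 ethyl (1R,4aS,8aR)-5,5-ethylenedioxy-1-[3-methoxy-2,4-bis(methoxymethoxy)benzyl]-4a-methyl-2-oxodecahydronaphthalene-1-carboxylate, via lithium enolate 17 (not isolated)
Conditions: Li, NH3(l)/THF, t-BuOH (1 equiv), −78 °C; isoprene; NH3 off; 16, DMPU, 0 °C → rt
Reagents that add atoms: none
Why: In this dissolving-metal reductive alkylation of an enone, axial protonation of the β-carbanion should give 10α-H (trans-decalin), and the regiodefined β-keto ester enolate should be benzylated at C9 from the α face opposite the axial C5 methyl, leaving the ester axial (β).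

**Step 11**
Reactants: 18 ethyl (1R,4aS,8aR)-5,5-ethylenedioxy-1-[3-methoxy-2,4-bis(methoxymethoxy)benzyl]-4a-methyl-2-oxodecahydronaphthalene-1-carboxylate
Product: 19 ethyl (1R,4aS,8aR)-5,5-ethylenedioxy-1-[3-methoxy-2,4-bis(methoxymethoxy)benzyl]-4a-methyl-2-methylidenedecahydronaphthalene-1-carboxylate
Conditions: Ph3PCH3Br, KHMDS (slight deficit), THF/toluene, 0 → 60 °C
Reagents that add atoms: methyltriphenylphosphonium bromide C[P+](c1ccccc1)(c1ccccc1)c1ccccc1.[Br-]
Why: Wittig methylenation with an alkoxide-free ylide should convert the hindered C8 ketone without retro-Claisen cleavage, and quaternary C9 cannot epimerise.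

**Step 12**
Reactants: 19 ethyl (1R,4aS,8aR)-5,5-ethylenedioxy-1-[3-methoxy-2,4-bis(methoxymethoxy)benzyl]-4a-methyl-2-methylidenedecahydronaphthalene-1-carboxylate
Product: 20 ethyl (1S,2S,4aS,8aR)-5,5-ethylenedioxy-1-[3-methoxy-2,4-bis(methoxymethoxy)benzyl]-2,4a-dimethyldecahydronaphthalene-1-carboxylate
Conditions: H2 (1–3 atm), Pd/C, EtOAc, rt
Reagents that add atoms: none
Why: Heterogeneous catalytic hydrogenation should deliver hydrogen to C8 from the α face, because the β face is screened by the axial C9 ester and the C5 methyl, which places the new methyl equatorial (8β).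

**Step 13**
Reactants: 20 ethyl (1S,2S,4aS,8aR)-5,5-ethylenedioxy-1-[3-methoxy-2,4-bis(methoxymethoxy)benzyl]-2,4a-dimethyldecahydronaphthalene-1-carboxylate
Product: 21 ethyl (1S,2S,4aS,8aR)-1-[3-methoxy-2,4-bis(methoxymethoxy)benzyl]-2,4a-dimethyl-5-oxodecahydronaphthalene-1-carboxylate
Conditions: PPTS, acetone–H2O (9:1), 60 °C
Reagents that add atoms: water O
Why: Buffered acid-catalysed acetal hydrolysis should open the dioxolane while the less basic aryl MOM acetals and the hindered ester persist.

**Step 14**
Reactants: 21 ethyl (1S,2S,4aS,8aR)-1-[3-methoxy-2,4-bis(methoxymethoxy)benzyl]-2,4a-dimethyl-5-oxodecahydronaphthalene-1-carboxylate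
Product: 22 ethyl (1S,2S,4aS,8aR)-1-[3-methoxy-2,4-bis(methoxymethoxy)benzyl]-2,4a-dimethyl-5-methylidenedecahydronaphthalene-1-carboxylate
Conditions: Ph3PCH3Br, KHMDS, toluene, 0 → 80 °C
Reagents that add atoms: methyltriphenylphosphonium bromide C[P+](c1ccccc1)(c1ccccc1)c1ccccc1.[Br-]
Why: Wittig methylenation of the C4 ketone installs the exocyclic alkene after all reductions of C=C bonds are done, and the axial neopentyl ester is too hindered to react with the ylide.

**Step 15**
Reactants: 22 ethyl (1S,2S,4aS,8aR)-1-[3-methoxy-2,4-bis(methoxymethoxy)benzyl]-2,4a-dimethyl-5-methylidenedecahydronaphthalene-1-carboxylate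
Product: 23 {(1S,2S,4aS,8aR)-1-[3-methoxy-2,4-bis(methoxymethoxy)benzyl]-2,4a-dimethyl-5-methylidenedecahydronaphthalen-1-yl}methanol
Conditions: LiAlH4, THF, reflux; aq. NaOH work-up
Reagents that add atoms: none
Why: Hydride reduction of the hindered ester gives the C9 hydroxymethyl group, and the isolated alkene and the MOM acetals are inert to LiAlH4.

**Step 16**
Reactants: 23 {(1S,2S,4aS,8aR)-1-[3-methoxy-2,4-bis(methoxymethoxy)benzyl]-2,4a-dimethyl-5-methylidenedecahydronaphthalen-1-yl}methanol
Product: 26 methyl 5-{[(1S,2S,4aS,8aR)-1-(hydroxymethyl)-2,4a-dimethyl-5-methylidenedecahydronaphthalen-1-yl]methyl}-3-methoxy-2,4-bis(methoxymethoxy)benzoate, via dilithiated alcohol 24 (not isolated), via methyl carbonate 25 (not isolated)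
Conditions: n-BuLi (2.5 equiv), THF, −78 → 0 °C; ClCO2Me, −78 °C → rt; then K2CO3 (cat.), MeOH, rt
Reagents that add atoms: methyl chloroformate COC(=O)Cl
Why: Directed ortho-metalation should occur at the only ring C–H ortho to an OMOM group; acylation with the chloroformate gives the benzoate, and the carbonate formed at the alkoxide is removed by methanolysis, which only degenerately transesterifies the aryl ester.

**Step 17**
Reactants: 26 methyl 5-{[(1S,2S,4aS,8aR)-1-(hydroxymethyl)-2,4a-dimethyl-5-methylidenedecahydronaphthalen-1-yl]methyl}-3-methoxy-2,4-bis(methoxymethoxy)benzoate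
Product: 27 methyl 2,4-dihydroxy-5-{[(1S,2S,4aS,8aR)-1-(hydroxymethyl)-2,4a-dimethyl-5-methylidenedecahydronaphthalen-1-yl]methyl}-3-methoxybenzoate
Conditions: ZnBr2, n-PrSH, CH2Cl2, 0 °C → rt, short contact
Reagents that add atoms: none
Why: Lewis-acid-promoted acetal exchange with a thiol frees both phenols without a Brønsted acid, so the acid-labile exocyclic C4 alkene should not migrate.

**Compound list**
1 | 2-methylcyclohexane-1,3-dione | CC1C(=O)CCCC1=O | starting material
2 | acrolein | C=CC=O | starting material
3 | 3-(1-methyl-2,6-dioxocyclohexyl)propanal | O=CCCC1(C)C(=O)CCCC1=O | intermediate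
4 | (3aR,7aS)-3a-hydroxy-7a-methyloctahydroindene-3,7-dione | O=C1CCC[C@]2(O)C(=O)CC[C@]12C | intermediate
5 | (7aS)-7a-methyl-2,5,6,7a-tetrahydro-1H-indene-3,7-dione | O=C1CCC=C2C(=O)CC[C@]12C | intermediate
6 | (7aS)-7,7-ethylenedioxy-7a-methyl-1,2,5,6,7,7a-hexahydro-3H-inden-3-one | C1COC2(O1)CCC=C3C(=O)CC[C@]23C | intermediate
7 | ethyl diazoacetate | CCOC(=O)C=[N+]=[N-] | starting material
8 | ethyl lithiodiazoacetate | [Li]C(=[N+]=[N-])C(=O)OCC | intermediate
9 | diazo carbinol (C8-OH β, diazoacetate α) | C1COC2(O1)CCC=C3[C@](O)(C(=[N+]=[N-])C(=O)OCC)CC[C@]23C | intermediate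
10 | ethyl (4aS)-5,5-ethylenedioxy-4a-methyl-2-oxo-1,2,3,4,4a,5,6,7-octahydronaphthalene-1-carboxylate (C9 epimers and enol) | C1COC2(O1)CCC=C3C(C(=O)OCC)C(=O)CC[C@]23C | intermediate
11 | ethyl (4aS)-5,5-ethylenedioxy-4a-methyl-2-oxo-2,3,4,4a,5,6,7,8-octahydronaphthalene-1-carboxylate | C1COC2(O1)CCCC3=C(C(=O)OCC)C(=O)CC[C@]23C | intermediate
12 | 2-methoxybenzene-1,3-diol | COc1c(O)cccc1O | starting material
13 | 2-methoxy-1,3-bis(methoxymethoxy)benzene | COCOc1cccc(OCOC)c1OC | intermediate
14 | [3-methoxy-2,4-bis(methoxymethoxy)phenyl]lithium | [Li]c1ccc(OCOC)c(OC)c1OCOC | intermediate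
15 | [3-methoxy-2,4-bis(methoxymethoxy)phenyl]methanol | OCc1ccc(OCOC)c(OC)c1OCOC | intermediate
16 | 1-(bromomethyl)-3-methoxy-2,4-bis(methoxymethoxy)benzene | BrCc1ccc(OCOC)c(OC)c1OCOC | intermediate
17 | lithium enolate of the trans-fused keto ester (10α-H) | C1COC2(O1)CCC[C@H]3C(C(=O)OCC)=C(O[Li])CC[C@]23C | intermediate
18 | benzylated keto ester (9α-CH2Ar, 9β-CO2Et, 10α-H) | C1COC2(O1)CCC[C@H]3[C@](C(=O)OCC)(Cc4ccc(OCOC)c(OC)c4OCOC)C(=O)CC[C@]23C | intermediate
19 | C8 methylidene ester | C1COC2(O1)CCC[C@H]3[C@](C(=O)OCC)(Cc4ccc(OCOC)c(OC)c4OCOC)C(=C)CC[C@]23C | intermediate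
20 | 8β-methyl ester ketal | C1COC2(O1)CCC[C@H]3[C@](C(=O)OCC)(Cc4ccc(OCOC)c(OC)c4OCOC)[C@@H](C)CC[C@]23C | intermediate
21 | C4 ketone ester | O=C1CCC[C@H]2[C@](C(=O)OCC)(Cc3ccc(OCOC)c(OC)c3OCOC)[C@@H](C)CC[C@]12C | intermediate
22 | C4 methylidene ester | C=C1CCC[C@H]2[C@](C(=O)OCC)(Cc3ccc(OCOC)c(OC)c3OCOC)[C@@H](C)CC[C@]12C | intermediate
23 | C9 hydroxymethyl compound | C=C1CCC[C@H]2[C@](CO)(Cc3ccc(OCOC)c(OC)c3OCOC)[C@@H](C)CC[C@]12C | intermediate
24 | dilithiated alcohol (O-Li and aryl-Li) | C=C1CCC[C@H]2[C@](CO[Li])(Cc3cc([Li])c(OCOC)c(OC)c3OCOC)[C@@H](C)CC[C@]12C | intermediate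
25 | aryl methyl ester with C9 CH2OCO2Me | C=C1CCC[C@H]2[C@](COC(=O)OC)(Cc3cc(C(=O)OC)c(OCOC)c(OC)c3OCOC)[C@@H](C)CC[C@]12C | intermediate
26 | bis-MOM ether of the target | C=C1CCC[C@H]2[C@](CO)(Cc3cc(C(=O)OC)c(OCOC)c(OC)c3OCOC)[C@@H](C)CC[C@]12C | intermediate
27 | methyl 2,4-dihydroxy-5-{[(1S,2S,4aS,8aR)-1-(hydroxymethyl)-2,4a-dimethyl-5-methylidenedecahydronaphthalen-1-yl]methyl}-3-methoxybenzoate | C=C1CCC[C@H]2[C@](CO)(Cc3cc(C(=O)OC)c(O)c(OC)c3O)[C@@H](C)CC[C@]12C | target

**Totals**
- Total step count: 17.
- Longest linear sequence: 14 (steps 1–6 and 10–17).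

**Steps most likely to fail**

Step 6. What may go wrong: competing migration of the C7 methylene, O–H insertion or retro-aldol loss of diazoacetate before carbene formation, or incomplete movement of the alkene into conjugation.
Fallback, from 6 back to 11, keeps the five-to-six enlargement but makes it by cyclopropanation and electrocyclic opening.
- 1,4-Hydrosilylation of 6 (Et3SiH, RhCl(PPh3)3) would give the ring-fusion triethylsilyl enol ether F1.
- Dibromocarbene (CHBr3, KOt-Bu, pentane) would add to its C8=C10 bond opposite the C5 methyl to give the siloxy dibromocyclopropane F2.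
- On warming, F2 opens across the C8–C10 bond with loss of the silyl bromide to give the ring-enlarged 9-bromo enone F3.
- Pd-catalysed ethoxycarbonylation of F3 (Pd(OAc)2, dppf, CO, EtOH, Et3N) gives 11.

Step 10. What may go wrong: deprotonation of the enone ester at the γ position instead of electron transfer, O-alkylation, self-condensation of the electron-rich bromide, or erosion of facial selectivity.
Fallback, from 11 and 15 back to 18, separates the two events and changes the electrophile.
- 11 is reduced with Li/NH3 and quenched with NH4Cl to give the isolable trans-fused β-keto ester F4.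
- Alcohol 15 is acylated (ClCO2Me, pyridine) to the stable benzyl methyl carbonate F5.
- F4 is benzylated with F5 under Pd catalysis ([Pd(allyl)(cod)]BF4, dppf, 80 °C) through an η3-benzylpalladium species, which should again approach the α face.

Step 16. What may go wrong: lateral (benzylic) metalation, sluggish ring lithiation in the presence of alkoxide aggregates, or addition of the aryllithium to the ester just formed.
Fallback, from 21 back to 26, replaces metalation by electrophilic halogenation and carbonylation, carried out before any alkene or free alcohol is present.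
- NBS (MeCN, 0 °C) brominates 21 at the only ring position ortho/para to both MOM-oxy groups, giving the bromo keto ester F6.
- Wittig methylenation of F6 gives the bromo alkene ester F7.
- DIBAL-H (toluene) reduces the ester of F7 without touching the aryl bromide, giving the bromo alcohol F8.
- Pd-catalysed methoxycarbonylation of F8 (Pd(OAc)2, Xantphos, CO, MeOH, Et3N) gives 26.

**Further compounds**
F1 | step 6 | (7aS)-7,7-ethylenedioxy-7a-methyl-3-(triethylsilyloxy)-2,4,5,6,7,7a-hexahydro-1H-indene | C1COC2(O1)CCCC3=C(O[Si](CC)(CC)CC)CC[C@]23C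
F2 | step 6 | siloxy dibromocyclopropane (CBr2 bridging C8 and C10 on the α face) | C1COC2(O1)CCC[C@@]34C(Br)(Br)[C@]3(O[Si](CC)(CC)CC)CC[C@]24C
F3 | step 6 | (4aS)-1-bromo-5,5-ethylenedioxy-4a-methyl-4,4a,5,6,7,8-hexahydronaphthalen-2(3H)-one | C1COC2(O1)CCCC3=C(Br)C(=O)CC[C@]23C
F4 | step 10 | trans-fused β-keto ester (10α-H; C9 epimers and enol) | C1COC2(O1)CCC[C@H]3C(C(=O)OCC)C(=O)CC[C@]23C
F5 | step 10 | 3-methoxy-2,4-bis(methoxymethoxy)benzyl methyl carbonate | COC(=O)OCc1ccc(OCOC)c(OC)c1OCOC
F6 | step 16 | bromo keto ester (aryl bromide of 21) | O=C1CCC[C@H]2[C@](C(=O)OCC)(Cc3cc(Br)c(OCOC)c(OC)c3OCOC)[C@@H](C)CC[C@]12C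
F7 | step 16 | bromo alkene ester (aryl bromide of 22) | C=C1CCC[C@H]2[C@](C(=O)OCC)(Cc3cc(Br)c(OCOC)c(OC)c3OCOC)[C@@H](C)CC[C@]12C
F8 | step 16 | bromo alcohol (aryl bromide of 23) | C=C1CCC[C@H]2[C@](CO)(Cc3cc(Br)c(OCOC)c(OC)c3OCOC)[C@@H](C)CC[C@]12C
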